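**Retrosynthetic overview**
- The last C–O cleavage is demethylation of the ring B methyl ether. Before it, the two ring A C–Br bonds (ortho and para to the ring A hydroxyl) are made by electrophilic bromination of a free ring A phenol.
- The strategy rests on ring B: its hydroxyl carbon C1 lies between C2 (diaryl ether oxygen) and C6 (bromine). In a 2,5-dibromophenyl aryl ether this carbon carries the only hydrogen flanked by O and Br, so that C–H is converted into C–OH by deprotonation, borylation and oxidation.
- The diaryl ether C–O bond comes from Chan–Lam coupling of 2,5-dibromophenol with 2-(methoxymethoxy)phenylboronic acid.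
- Both benzene rings are purchased and no ring is formed. A MOM group on ring A and a methyl group on ring B keep the two hydroxyls distinct, so that only ring A is brominated.

Key step: step 2

Remark: in step 1 the copper acetate is counted as the stoichiometric oxidant of the C–O coupling. Air may reoxidise part of it without changing the product.

**Step 1**
Reactants: 1 2,5-dibromophenol; 2 2-(methoxymethoxy)phenylboronic acid
Product: 3 1,4-dibromo-2-[2-(methoxymethoxy)phenoxy]benzene
Conditions: Cu(OAc)2 (2 equiv), pyridine (5 equiv), 4 Å molecular sieves, CH2Cl2, air, rt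
Reagents that add atoms: none
Why: Chan–Lam oxidative O-arylation mediated by divalent copper acetate runs at room temperature, where the aryl bromides and the MOM acetal should be untouched, and an ortho-halophenol is an accepted partner.

**Step 2**
Reactants: 3 1,4-dibromo-2-[2-(methoxymethoxy)phenoxy]benzene; 4 triisopropyl borate
Product: 7 3,6-dibromo-2-[2-(methoxymethoxy)phenoxy]phenol, via aryllithium 5 (not isolated), via lithium aryltriisopropoxyborate 6 (not isolated)
Conditions: lithium 2,2,6,6-tetramethylpiperidide (1.5 equiv, from 2,2,6,6-tetramethylpiperidine and n-BuLi) added to 3 and B(OiPr)3 (2 equiv), THF, −78 °C; then AcOH, 30% H2O2, 0 °C to rt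
Reagents that add atoms: hydrogen peroxide, OO
Why: Deprotonative metalation with in situ borate quench and oxidative hydroxylation: the hindered, non-nucleophilic lithium amide removes the one ring B proton acidified inductively by both the adjacent ether oxygen and the adjacent bromine, without bromine–lithium exchange, to give aryllithium 5. Because triisopropyl borate is already present and tolerates the amide at −78 °C, 5 should be captured as borate 6 before it can expel LiBr to an aryne or start a bromine migration. After acidification, hydroperoxide adds to boron and the aryl group shifts from boron to oxygen with retention at carbon, and hydrolysis of the borate ester releases the phenol, so the new C–O bond stands where the proton was removed. The closest known reaction type is the amide-base metalation of 1,4-dibromo-2-fluorobenzene and of 3-bromoanisole-type ethers between the heteroatom and bromine, followed by borate trapping and peroxide oxidation. No ring is closed and no stereocentre is formed. The step needs site selectivity among seven aryl C–H bonds and chemoselectivity over halogen–metal exchange: the first is secured by the unique O/Br-flanked hydrogen (ring A bears no halogen and its acetal-directed metalation is slow with a lithium amide at −78 °C), the second by using an amide base and not an alkyllithium.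

**Step 3**
Reactants: 7 3,6-dibromo-2-[2-(methoxymethoxy)phenoxy]phenol
Product: 8 1,4-dibromo-2-methoxy-3-[2-(methoxymethoxy)phenoxy]benzene
Conditions: MeI, K2CO3, DMF, rt
Reagents that add atoms: iodomethane, CI
Why: Williamson O-methylation of an acidic, halogen-flanked phenoxide is reliable, and it masks the ring B hydroxyl so that this ring is no longer a free phenol in the later bromination.

**Step 4**
Reactants: 8 1,4-dibromo-2-methoxy-3-[2-(methoxymethoxy)phenoxy]benzene
Product: 9 2-(3,6-dibromo-2-methoxyphenoxy)phenol
Conditions: HCl (1.25 M in MeOH), 45 °C
Reagents that add atoms: none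
Why: Acid-catalysed acetal exchange with methanol removes the MOM group, while the aryl methyl ether, the diaryl ether and the aryl bromides are stable to dilute methanolic acid.

**Step 5**
Reactants: 9 2-(3,6-dibromo-2-methoxyphenoxy)phenol
Product: 10 2,4-dibromo-6-(3,6-dibromo-2-methoxyphenoxy)phenol
Conditions: Br2 (2.05 equiv), AcOH, 0 °C to rt; aqueous Na2S2O3 quench
Reagents that add atoms: bromine, BrBr
Why: Electrophilic aromatic bromination is directed by the free hydroxyl of ring A to its para and then its open ortho position, while ring B, a doubly brominated anisole-type ring, should react far more slowly.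

**Step 6**
Reactants: 10 2,4-dibromo-6-(3,6-dibromo-2-methoxyphenoxy)phenol
Product: 11 3,6-dibromo-2-(3,5-dibromo-2-hydroxyphenoxy)phenol (target)
Conditions: BBr3 (3 equiv), CH2Cl2, −78 °C to rt; then H2O
Reagents that add atoms: none
Why: Lewis-acid O-demethylation with BBr3 (boron coordination to oxygen, bromide attack on the methyl group) cleaves the aryl methyl ether without touching aryl bromides or the diaryl ether linkage.

**Compound list**
1 | 2,5-dibromophenol | Oc1cc(Br)ccc1Br | starting material
2 | 2-(methoxymethoxy)phenylboronic acid | COCOc1ccccc1B(O)O | starting material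
3 | 1,4-dibromo-2-[2-(methoxymethoxy)phenoxy]benzene | COCOc1ccccc1Oc1cc(Br)ccc1Br | intermediate
4 | triisopropyl borate | CC(C)OB(OC(C)C)OC(C)C | starting material
5 | {3,6-dibromo-2-[2-(methoxymethoxy)phenoxy]phenyl}lithium (aryllithium) | [Li]c1c(Br)ccc(Br)c1Oc1ccccc1OCOC | intermediate
6 | lithium {3,6-dibromo-2-[2-(methoxymethoxy)phenoxy]phenyl}triisopropoxyborate | [Li+].CC(C)O[B-](OC(C)C)(OC(C)C)c1c(Br)ccc(Br)c1Oc1ccccc1OCOC | intermediate
7 | 3,6-dibromo-2-[2-(methoxymethoxy)phenoxy]phenol | COCOc1ccccc1Oc1c(Br)ccc(Br)c1O | intermediate
8 | 1,4-dibromo-2-methoxy-3-[2-(methoxymethoxy)phenoxy]benzene | COCOc1ccccc1Oc1c(Br)ccc(Br)c1OC | intermediate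
9 | 2-(3,6-dibromo-2-methoxyphenoxy)phenol | COc1c(Br)ccc(Br)c1Oc1ccccc1O | intermediate
10 | 2,4-dibromo-6-(3,6-dibromo-2-methoxyphenoxy)phenol | COc1c(Br)ccc(Br)c1Oc1cc(Br)cc(Br)c1O | intermediate
11 | 3,6-dibromo-2-(3,5-dibromo-2-hydroxyphenoxy)phenol | Oc1c(Br)cc(Br)cc1Oc1c(Br)ccc(Br)c1O | target

**Total step count:** 6
**Longest linear sequence:** 6 steps (1 → 3 → 7 → 8 → 9 → 10 → 11)

**Steps most likely to fail**

Step 2. The deprotonation may lose site control (metalation next to a single bromine, or ortho to the acetal oxygen on ring A). The aryllithium may also eliminate LiBr before boron capture, or the crowded arylboron species may protodeboronate before oxidation. The fallback brings the ring B oxygen in through a carbonyl group and avoids any aryl anion; it sets out from 1 and comes back at 8. Magnesium-mediated ortho-formylation of 1 (MgCl2, Et3N, paraformaldehyde, MeCN, reflux) can only occur at the single free ortho position and should give 3,6-dibromo-2-hydroxybenzaldehyde F1. Methylation (MeI, K2CO3, DMF) gives 3,6-dibromo-2-methoxybenzaldehyde F2. Baeyer–Villiger oxidation with mCPBA in CH2Cl2, with aryl migration favoured by the ortho methoxy group, gives 3,6-dibromo-2-methoxyphenyl formate F3, which is methanolysed in the same flask (K2CO3, MeOH) to 3,6-dibromo-2-methoxyphenol F4. Chan–Lam coupling of F4 with 2 under the conditions of step 1 then gives 8 directly.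

Step 1. With ortho substituents on both partners, transmetalation and C–O bond formation at copper may be slow, so that protodeboronation and oxidative homocoupling consume the boronic acid. The fallback makes the ether by nucleophilic aromatic substitution and creates the ring A oxygen afterwards; it sets out from 1 and comes back at 3. Phenol 1 and commercial 2-fluorobenzaldehyde (K2CO3, DMAc, 130 °C) should give 2-(2,5-dibromophenoxy)benzaldehyde F5 by displacement of the aldehyde-activated fluoride. Baeyer–Villiger oxidation with mCPBA gives 2-(2,5-dibromophenoxy)phenyl formate F6, methanolysed (K2CO3, MeOH) to 2-(2,5-dibromophenoxy)phenol F7. Protection with chloromethyl methyl ether and iPr2NEt in CH2Cl2 gives 3.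

Step 5. Ring selectivity of the bromination may erode, with attack on ring B para to its methoxy group or a third bromination of ring A. The fallback replaces the donating methyl ether on ring B by a deactivating ester; it sets out from 7 and comes back at 11. Acetylation of 7 (Ac2O, pyridine) gives 3,6-dibromo-2-[2-(methoxymethoxy)phenoxy]phenyl acetate F8. Anhydrous acid (TFA, CH2Cl2, rt, then aqueous work-up) removes the MOM group to give 3,6-dibromo-2-(2-hydroxyphenoxy)phenyl acetate F9. Bromination (Br2, AcOH) now meets a strongly deactivated ring B and should give 3,6-dibromo-2-(3,5-dibromo-2-hydroxyphenoxy)phenyl acetate F10. Mild methanolysis (K2CO3, MeOH, rt) releases 11 without the BBr3 step.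

**Further compounds**
F1 | step 2 | 3,6-dibromo-2-hydroxybenzaldehyde | O=Cc1c(O)c(Br)ccc1Br
F2 | step 2 | 3,6-dibromo-2-methoxybenzaldehyde | O=Cc1c(OC)c(Br)ccc1Br
F3 | step 2 | 3,6-dibromo-2-methoxyphenyl formate | O=COc1c(OC)c(Br)ccc1Br
F4 | step 2 | 3,6-dibromo-2-methoxyphenol | Oc1c(OC)c(Br)ccc1Br
F5 | step 1 | 2-(2,5-dibromophenoxy)benzaldehyde | O=Cc1ccccc1Oc1cc(Br)ccc1Br
F6 | step 1 | 2-(2,5-dibromophenoxy)phenyl formate | O=COc1ccccc1Oc1cc(Br)ccc1Br
F7 | step 1 | 2-(2,5-dibromophenoxy)phenol | Oc1ccccc1Oc1cc(Br)ccc1Br
F8 | step 5 | 3,6-dibromo-2-[2-(methoxymethoxy)phenoxy]phenyl acetate | CC(=O)Oc1c(Br)ccc(Br)c1Oc1ccccc1OCOC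
F9 | step 5 | 3,6-dibromo-2-(2-hydroxyphenoxy)phenyl acetate | CC(=O)Oc1c(Br)ccc(Br)c1Oc1ccccc1O
F10 | step 5 | 3,6-dibromo-2-(3,5-dibromo-2-hydroxyphenoxy)phenyl acetate | CC(=O)Oc1c(Br)ccc(Br)c1Oc1cc(Br)cc(Br)c1O
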